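**Retrosynthetic overview**
- The target is reached by fluoride removal of two aryl silyl ethers from its 7-O-TIPS, 4'-O-TBS derivative.
- The strategy rests on ring A: C5 (OH), C6 (prenyl) and C7 (O) are contiguous and C8 carries H, which is the pattern a vinylketene and a 1-siloxyalkyne deliver. O1, C2, C3, C4 and the C4a=C8a bond already exist as a chiral 2,3-dihydro-4H-pyran-4-one. Ring A is therefore cut at C8–C8a, C5–C6, C7–C8 and C4a–C5 into a 6-(diazoacetyl)dihydropyranone and a prenyl siloxyalkyne.
- Ring C, with the C2 stereocentre, comes from a catalytic asymmetric hetero-Diels–Alder reaction of the ring B aldehyde with a 1,3-bis(silyloxy)diene bearing the carboxylate; the ester is then converted to acid and diazoketone.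
- Ring B is 4-hydroxybenzaldehyde, C-geranylated at C3'; the siloxyalkyne comes from 4-methylpent-3-enoic acid by ynolate silylation.
- Ring order: B (purchased), then C (step 4), then A (step 9).

Key step: step 9

Abbreviations: geranyl = (2E)-3,7-dimethylocta-2,6-dien-1-yl; prenyl = 3-methylbut-2-en-1-yl; TBS = tert-butyldimethylsilyl; TIPS = triisopropylsilyl.
Assumption: the Ti(OiPr)4/(S)-BINOL catalyst is taken to direct the nucleophile to the Si face of the aryl aldehyde, as this catalyst class does with benzaldehyde-type substrates; if the sense proves opposite, (R)-BINOL is used with no other change.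

**Step 1**
Reactants: 1 4-hydroxybenzaldehyde; 2 geranyl bromide
Product: 3 3-geranyl-4-hydroxybenzaldehyde
Conditions: KOH (10% aq.), 25 °C
Reagents that add atoms: none
Why: Ortho C-alkylation of a phenoxide in water, where hydrogen bonding to the phenoxide oxygen favours attack through carbon, the blocked para position leaves only C3, and SN2 displacement at the primary allylic bromide keeps the E geometry; the O-geranyl ether is the expected separable by-product.

**Step 2**
Reactants: 3 3-geranyl-4-hydroxybenzaldehyde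
Product: 4 4-(tert-butyldimethylsilyloxy)-3-geranylbenzaldehyde
Conditions: t-BuMe2SiCl, imidazole, DMF, 25 °C
Reagents that add atoms: tert-butyldimethylsilyl chloride, CC(C)(C)[Si](C)(C)Cl
Why: Imidazole-promoted silylation of the phenol, which masks the acidic OH that would otherwise quench the titanium catalyst of step 4 and trap the ketene of step 9.

**Step 3**
Reactants: 5 methyl 2,4-dioxopentanoate
Product: 6 methyl (2Z)-2,4-bis(trimethylsilyloxy)penta-2,4-dienoate
Conditions: Me3SiOTf (2.2 equiv), Et3N (2.5 equiv), Et2O, 0 °C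
Reagents that add atoms: trimethylsilyl trifluoromethanesulfonate, C[Si](C)(C)OS(=O)(=O)C(F)(F)F
Why: Double O-silylation (soft enolisation) of a 1,3-dicarbonyl compound to a Chan-type 1,3-bis(silyloxy)diene; both possible mono-silyl enol ethers converge on 6, and the C2=C3 geometry is of no consequence because that bond ends up in the ring.

**Step 4**
Reactants: 4 4-(tert-butyldimethylsilyloxy)-3-geranylbenzaldehyde; 6 methyl (2Z)-2,4-bis(trimethylsilyloxy)penta-2,4-dienoate
Product: 8 methyl (2S)-2-[4-(tert-butyldimethylsilyloxy)-3-geranylphenyl]-4-oxo-3,4-dihydro-2H-pyran-6-carboxylate, via silyl aldol adduct 7 (not isolated)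
Conditions: Ti(OiPr)4 (10 mol%), (S)-BINOL (20 mol%), 4 Å MS, Et2O, −20 °C; then CF3CO2H, CH2Cl2, 0 °C
Reagents that add atoms: none
Why: Hetero-Diels–Alder reaction run by its Mukaiyama aldol/cyclocondensation pathway, in which the chiral Ti–BINOL Lewis acid directs the terminal CH2 of 6 to the Si face of the aldehyde and so sets C2 as S in adduct 7, after which acid desilylates and closes ring C through attack of the carbinol oxygen on the keto-ester carbon with loss of silanol, leaving the new stereocentre untouched.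

**Step 5**
Reactants: 8 methyl (2S)-2-[4-(tert-butyldimethylsilyloxy)-3-geranylphenyl]-4-oxo-3,4-dihydro-2H-pyran-6-carboxylate
Product: 9 (2S)-2-[4-(tert-butyldimethylsilyloxy)-3-geranylphenyl]-4-oxo-3,4-dihydro-2H-pyran-6-carboxylic acid
Conditions: Me3SnOH (4 equiv), ClCH2CH2Cl, 70 °C; then 0.1 M HCl wash
Reagents that add atoms: trimethyltin hydroxide, C[Sn](C)(C)O
Why: Methyl ester hydrolysis with Me3SnOH, whose tin-bound hydroxide cleaves the unhindered ester under near-neutral conditions and so avoids the conjugate addition or E1cB opening of the C2–O1 bond and the loss of the aryl TBS ether that aqueous alkali could cause.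

**Step 6**
Reactants: 9 (2S)-2-[4-(tert-butyldimethylsilyloxy)-3-geranylphenyl]-4-oxo-3,4-dihydro-2H-pyran-6-carboxylic acid
Product: 11 (2S)-6-(diazoacetyl)-2-[4-(tert-butyldimethylsilyloxy)-3-geranylphenyl]-2,3-dihydro-4H-pyran-4-one, via acid chloride 10 (not isolated)
Conditions: 1-chloro-N,N,2-trimethylprop-1-en-1-amine, CH2Cl2, 0 °C; then CH2N2 (3 equiv), Et2O, −20 to 0 °C
Reagents that add atoms: diazomethane, C=[N+]=[N-]
Why: Acylation of diazomethane by an acid chloride (the first stage of an Arndt–Eistert sequence), where the chloroenamine makes the chloride without free HCl and so spares the trisubstituted alkenes, the fast acylation at low temperature should outrun dipolar cycloaddition to the donor-substituted C5=C6 bond, and a second equivalent of diazomethane takes up the HCl.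

**Step 7**
Reactants: 12 4-methylpent-3-enoic acid
Product: 13 ethyl 4-methylpent-3-enoate
Conditions: EtI, K2CO3, DMF, 25 °C
Reagents that add atoms: iodoethane, CCI
Why: SN2 O-alkylation of the carboxylate, chosen over acid-catalysed esterification because this β,γ-unsaturated acid lactonises under protic acid.

**Step 8**
Reactants: 13 ethyl 4-methylpent-3-enoate
Product: 16 5-methyl-1-(triisopropylsilyloxy)hex-4-en-1-yne, via lithium dibromoenolate 14 (not isolated), via lithium ynolate 15 (not isolated)
Conditions: CH2Br2 (2.2 equiv), lithium 2,2,6,6-tetramethylpiperidide (LiTMP, 2.1 equiv), THF, −78 °C; add 13; then n-BuLi, −78 to 25 °C; then i-Pr3SiCl, −78 to 25 °C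
Reagents that add atoms: dibromomethane, BrCBr; triisopropylsilyl chloride, CC(C)[Si](Cl)(C(C)C)C(C)C
Why: Kowalski ester homologation stopped at the ynolate, in which (dibromomethyl)lithium adds to the ester, the derived dibromoenolate undergoes bromine–lithium exchange and 1,2-shift of the prenyl group to the carbenoid carbon, and the bulky silyl chloride caps the ynolate on oxygen where a small one would give the silylketene.

**Step 9**
Reactants: 11 (2S)-6-(diazoacetyl)-2-[4-(tert-butyldimethylsilyloxy)-3-geranylphenyl]-2,3-dihydro-4H-pyran-4-one; 16 5-methyl-1-(triisopropylsilyloxy)hex-4-en-1-yne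
Product: 20 (2S)-2-[4-(tert-butyldimethylsilyloxy)-3-geranylphenyl]-5-hydroxy-6-prenyl-7-(triisopropylsilyloxy)-2,3-dihydro-4H-chromen-4-one, via vinylketene 17 (not isolated), via 4-vinylcyclobutenone 18 (not isolated), via dienylketene 19 (not isolated)
Conditions: 16 (1.5 equiv), hν (medium-pressure Hg lamp, Pyrex filter, λ > 300 nm, FEP-tube flow reactor), degassed ClCH2CH2Cl, 25 °C; then 80 °C in the dark
Reagents that add atoms: none
Why: Light expels N2 from 11 and the dihydropyranyl carbon migrates (photochemical Wolff rearrangement) to give vinylketene 17 with the new C8–C8a bond, whose ketene C=C adds 16 in a [2+2] that joins the electrophilic ketene carbon to the nucleophilic, prenyl-bearing alkyne carbon (C5–C6) and the ketene CH to the siloxy carbon (C7–C8), giving cyclobutenone 18. Reversible 4π electrocyclic opening of 18 gives dienylketene 19, and ring A closes by 6π electrocyclisation of the ketene carbon onto the enol-ether carbon C4a (C4a–C5), followed by enolisation to the C5 phenol, which is hydrogen-bonded to C4=O. The closest known reaction is the Danheiser benzannulation in its photochemical Wolff form, which joins α,β-unsaturated α'-diazo ketones and triisopropylsiloxyalkynes to resorcinol monosilyl ethers. No stereocentre is created, since the sp3 carbon of 18 becomes aromatic C8, and C2 should survive because no acid or base able to open the C2–O1 bond is present. The step needs regioselectivity in the [2+2], secured by the ketene/ynol-ether polarisation that places prenyl between the two oxygens, and selective excitation of the diazoketone, secured by filtered light and a short residence time so that the flavanone chromophore forms mainly in the dark thermal stage.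

**Step 10**
Reactants: 20 (2S)-2-[4-(tert-butyldimethylsilyloxy)-3-geranylphenyl]-5-hydroxy-6-prenyl-7-(triisopropylsilyloxy)-2,3-dihydro-4H-chromen-4-one
Product: 21 target
Conditions: Bu4NF, AcOH (1:1, 3 equiv), THF, 0 °C
Reagents that add atoms: none
Why: Fluoride-mediated cleavage of both aryl silyl ethers, buffered with acetic acid so that the phenoxides are protonated at once and the base-induced retro-oxa-Michael opening that would racemise C2 does not set in.

**Compound list**
1 | 4-hydroxybenzaldehyde | O=Cc1ccc(O)cc1 | starting material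
2 | geranyl bromide, (2E)-1-bromo-3,7-dimethylocta-2,6-diene | CC(C)=CCC/C(C)=C/CBr | starting material
3 | 3-geranyl-4-hydroxybenzaldehyde | CC(C)=CCC/C(C)=C/Cc1cc(C=O)ccc1O | intermediate
4 | 4-(tert-butyldimethylsilyloxy)-3-geranylbenzaldehyde | CC(C)=CCC/C(C)=C/Cc1cc(C=O)ccc1O[Si](C)(C)C(C)(C)C | intermediate
5 | methyl 2,4-dioxopentanoate | COC(=O)C(=O)CC(C)=O | starting material
6 | methyl (2Z)-2,4-bis(trimethylsilyloxy)penta-2,4-dienoate | COC(=O)/C(O[Si](C)(C)C)=C/C(=C)O[Si](C)(C)C | intermediate
7 | methyl (2Z,6S)-6-[4-(tert-butyldimethylsilyloxy)-3-geranylphenyl]-4-oxo-2,6-bis(trimethylsilyloxy)hex-2-enoate | CC(C)=CCC/C(C)=C/Cc1cc([C@H](CC(=O)/C=C(\O[Si](C)(C)C)C(=O)OC)O[Si](C)(C)C)ccc1O[Si](C)(C)C(C)(C)C | intermediate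
8 | methyl (2S)-2-[4-(tert-butyldimethylsilyloxy)-3-geranylphenyl]-4-oxo-3,4-dihydro-2H-pyran-6-carboxylate | CC(C)=CCC/C(C)=C/Cc1cc([C@@H]2CC(=O)C=C(C(=O)OC)O2)ccc1O[Si](C)(C)C(C)(C)C | intermediate
9 | (2S)-2-[4-(tert-butyldimethylsilyloxy)-3-geranylphenyl]-4-oxo-3,4-dihydro-2H-pyran-6-carboxylic acid | CC(C)=CCC/C(C)=C/Cc1cc([C@@H]2CC(=O)C=C(C(=O)O)O2)ccc1O[Si](C)(C)C(C)(C)C | intermediate
10 | (2S)-2-[4-(tert-butyldimethylsilyloxy)-3-geranylphenyl]-4-oxo-3,4-dihydro-2H-pyran-6-carbonyl chloride | CC(C)=CCC/C(C)=C/Cc1cc([C@@H]2CC(=O)C=C(C(Cl)=O)O2)ccc1O[Si](C)(C)C(C)(C)C | intermediate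
11 | (2S)-6-(diazoacetyl)-2-[4-(tert-butyldimethylsilyloxy)-3-geranylphenyl]-2,3-dihydro-4H-pyran-4-one | CC(C)=CCC/C(C)=C/Cc1cc([C@@H]2CC(=O)C=C(C(=O)C=[N+]=[N-])O2)ccc1O[Si](C)(C)C(C)(C)C | intermediate
12 | 4-methylpent-3-enoic acid | CC(C)=CCC(=O)O | starting material
13 | ethyl 4-methylpent-3-enoate | CCOC(=O)CC=C(C)C | intermediate
14 | lithium 1,1-dibromo-5-methylhexa-1,4-dien-2-olate | [Li+].[O-]C(CC=C(C)C)=C(Br)Br | intermediate
15 | lithium 5-methylhex-4-en-1-yn-1-olate | [Li+].[O-]C#CCC=C(C)C | intermediate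
16 | 5-methyl-1-(triisopropylsilyloxy)hex-4-en-1-yne | CC(C)=CCC#CO[Si](C(C)C)(C(C)C)C(C)C | intermediate
17 | (2S)-2-[4-(tert-butyldimethylsilyloxy)-3-geranylphenyl]-6-(2-oxoethenyl)-2,3-dihydro-4H-pyran-4-one | CC(C)=CCC/C(C)=C/Cc1cc([C@@H]2CC(=O)C=C(C=C=O)O2)ccc1O[Si](C)(C)C(C)(C)C | intermediate
18 | 4-{(2S)-2-[4-(tert-butyldimethylsilyloxy)-3-geranylphenyl]-4-oxo-3,4-dihydro-2H-pyran-6-yl}-2-prenyl-3-(triisopropylsilyloxy)cyclobut-2-en-1-one, both epimers at the cyclobutenone sp3 carbon | CC(C)=CCC/C(C)=C/Cc1cc([C@@H]2CC(=O)C=C(C3C(=O)C(CC=C(C)C)=C3O[Si](C(C)C)(C(C)C)C(C)C)O2)ccc1O[Si](C)(C)C(C)(C)C | intermediate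
19 | (2S)-2-[4-(tert-butyldimethylsilyloxy)-3-geranylphenyl]-6-[4-oxo-3-prenyl-2-(triisopropylsilyloxy)buta-1,3-dien-1-yl]-2,3-dihydro-4H-pyran-4-one, pyranyl and ketene-bearing carbons cis | CC(C)=CCC/C(C)=C/Cc1cc([C@@H]2CC(=O)C=C(/C=C(/O[Si](C(C)C)(C(C)C)C(C)C)C(CC=C(C)C)=C=O)O2)ccc1O[Si](C)(C)C(C)(C)C | intermediate
20 | (2S)-2-[4-(tert-butyldimethylsilyloxy)-3-geranylphenyl]-5-hydroxy-6-prenyl-7-(triisopropylsilyloxy)-2,3-dihydro-4H-chromen-4-one | CC(C)=CCC/C(C)=C/Cc1cc([C@@H]2CC(=O)c3c(cc(O[Si](C(C)C)(C(C)C)C(C)C)c(CC=C(C)C)c3O)O2)ccc1O[Si](C)(C)C(C)(C)C | intermediate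
21 | (2S)-2-(3-geranyl-4-hydroxyphenyl)-5,7-dihydroxy-6-prenyl-2,3-dihydro-4H-chromen-4-one | CC(C)=CCC/C(C)=C/Cc1cc([C@@H]2CC(=O)c3c(cc(O)c(CC=C(C)C)c3O)O2)ccc1O | target

**Totals**
Total step count: 10. Longest linear sequence: 7 steps (steps 1, 2, 4, 5, 6, 9, 10).

**Steps most likely to fail**

Step 9. Light absorbed by the aryl ether and enone chromophores may cleave the C2–O1 bond and erode the configuration at C2. The vinylketene may also be captured too slowly by the hindered siloxyalkyne, so that it dimerises or acylates the phenolic product.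
Fallback: it sets out from siloxyalkyne 16 and returns at 20. Ring A is built on an achiral pyranone and C2 is set afterwards.
- Commercial 4-oxo-4H-pyran-2-carboxylic acid would be converted with the chloroenamine of step 6 into 4-oxo-4H-pyran-2-carbonyl chloride F1, and with diazomethane into 2-(diazoacetyl)-4H-pyran-4-one F2.
- Benzannulation of F2 with 16 by the same cascade should give 5-hydroxy-6-prenyl-7-(triisopropylsilyloxy)-4H-chromen-4-one F3, which has no stereocentre to lose.
- Separately, 4-bromophenol would be C-geranylated as in step 1 to 4-bromo-2-geranylphenol F4 and silylated (t-BuMe2SiCl, imidazole) to (4-bromo-2-geranylphenoxy)(tert-butyl)dimethylsilane F5.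
- Bromine–lithium exchange (n-BuLi, THF, −78 °C), B(OiPr)3 and aqueous work-up would give [4-(tert-butyldimethylsilyloxy)-3-geranylphenyl]boronic acid F6.
- Rhodium-catalysed asymmetric 1,4-addition of F6 to F3 ([RhCl(C2H4)2]2, chiral diene ligand of the enantiomer that gives 2S, catalytic aqueous KOH, toluene, 25 °C) would then deliver 20.

Step 4. The electron-rich aldehyde may react sluggishly with the ester-deactivated diene, with incomplete facial control. Acid-promoted ionisation at the benzylic carbinol during ring closure may also erode the enantiomeric purity.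
Fallback: it sets out from aldehyde 4 and returns at ester 8. The stereocentre is set by a reagent-controlled allylation and ring C is closed by Claisen condensation and cyclodehydration.
- Brown allylation with the B-allyldiisopinocampheylborane antipode that adds to the Si face (Et2O, −78 °C, ethanolamine work-up) would give (1S)-1-[4-(tert-butyldimethylsilyloxy)-3-geranylphenyl]but-3-en-1-ol F7.
- Et3SiCl and imidazole would give its triethylsilyl ether F8.
- Tsuji–Wacker oxidation of the terminal alkene (PdCl2 cat., CuCl, O2, DMF/H2O) would give (4S)-4-[4-(tert-butyldimethylsilyloxy)-3-geranylphenyl]-4-(triethylsilyloxy)butan-2-one F9.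
- The kinetic methyl enolate (LiN(SiMe3)2, THF, −78 °C) would be condensed with dimethyl oxalate to give methyl (6S)-6-[4-(tert-butyldimethylsilyloxy)-3-geranylphenyl]-2,4-dioxo-6-(triethylsilyloxy)hexanoate F10.
- CF3CO2H in wet CH2Cl2 would remove the triethylsilyl group and cyclodehydrate F10 to 8.

Step 8. The doubly activated C2 methylene of the β,γ-unsaturated ester may be deprotonated by (dibromomethyl)lithium or LiTMP in competition with carbonyl addition. That would move the alkene into conjugation and leave little ynolate.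
Fallback: it sets out from ester 13 and returns at lithium ynolate 15, which is silylated to 16 as in step 8. The ynolate is made by oxidation of an acetylide and no longer from the ester carbonyl.
- i-Bu2AlH (CH2Cl2, −78 °C) would give 4-methylpent-3-enal F11.
- Ramirez olefination (CBr4, PPh3, Zn, CH2Cl2, 0 °C) would give 1,1-dibromo-5-methylhexa-1,4-diene F12.
- n-BuLi (2 equiv, THF, −78 °C; Corey–Fuchs) would give lithium 5-methylhex-4-en-1-ynide F13.
- Oxidation with lithium tert-butyl peroxide (t-BuOOH and LiN(SiMe3)2, THF, −78 to 0 °C; Julia ynolate synthesis) would give 15.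

**Further compounds**
F1 | step 9 | 4-oxo-4H-pyran-2-carbonyl chloride | O=C(Cl)C1=CC(=O)C=CO1
F2 | step 9 | 2-(diazoacetyl)-4H-pyran-4-one | [N-]=[N+]=CC(=O)C1=CC(=O)C=CO1
F3 | step 9 | 5-hydroxy-6-prenyl-7-(triisopropylsilyloxy)-4H-chromen-4-one | O=C1C=COc2cc(O[Si](C(C)C)(C(C)C)C(C)C)c(CC=C(C)C)c(O)c12
F4 | step 9 | 4-bromo-2-geranylphenol | CC(C)=CCC/C(C)=C/Cc1cc(Br)ccc1O
F5 | step 9 | (4-bromo-2-geranylphenoxy)(tert-butyl)dimethylsilane | CC(C)=CCC/C(C)=C/Cc1cc(Br)ccc1O[Si](C)(C)C(C)(C)C
F6 | step 9 | [4-(tert-butyldimethylsilyloxy)-3-geranylphenyl]boronic acid | CC(C)=CCC/C(C)=C/Cc1cc(B(O)O)ccc1O[Si](C)(C)C(C)(C)C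
F7 | step 4 | (1S)-1-[4-(tert-butyldimethylsilyloxy)-3-geranylphenyl]but-3-en-1-ol | CC(C)=CCC/C(C)=C/Cc1cc([C@H](CC=C)O)ccc1O[Si](C)(C)C(C)(C)C
F8 | step 4 | (1S)-1-[4-(tert-butyldimethylsilyloxy)-3-geranylphenyl]but-3-en-1-yl triethylsilyl ether | CC(C)=CCC/C(C)=C/Cc1cc([C@H](CC=C)O[Si](CC)(CC)CC)ccc1O[Si](C)(C)C(C)(C)C
F9 | step 4 | (4S)-4-[4-(tert-butyldimethylsilyloxy)-3-geranylphenyl]-4-(triethylsilyloxy)butan-2-one | CC(C)=CCC/C(C)=C/Cc1cc([C@H](CC(C)=O)O[Si](CC)(CC)CC)ccc1O[Si](C)(C)C(C)(C)C
F10 | step 4 | methyl (6S)-6-[4-(tert-butyldimethylsilyloxy)-3-geranylphenyl]-2,4-dioxo-6-(triethylsilyloxy)hexanoate | CC(C)=CCC/C(C)=C/Cc1cc([C@H](CC(=O)CC(=O)C(=O)OC)O[Si](CC)(CC)CC)ccc1O[Si](C)(C)C(C)(C)C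
F11 | step 8 | 4-methylpent-3-enal | CC(C)=CCC=O
F12 | step 8 | 1,1-dibromo-5-methylhexa-1,4-diene | CC(C)=CCC=C(Br)Br
F13 | step 8 | lithium 5-methylhex-4-en-1-ynide | [Li+].[C-]#CCC=C(C)C
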